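**Retrosynthetic overview**
1. Rings: A (2,4,6-trihydroxyphenyl)–O–B–O–C–O–D(–O–E–O–F (3,4,5-trihydroxyphenyl)). Target 26 comes from tridecamethyl ether 24 by global O-demethylation.
2. Every Ar–O–Ar bond is cut to ArO⁻ + a fluorobenzaldehyde (metal-free SNAr). The CHO activates the fluoride and is then turned into the next phenol by Baeyer–Villiger oxidation, the reverse polarity of the usual Ullmann plan.
3. Growth runs in two directions from central ring D. Each double Baeyer–Villiger unveils one open phenol and one 2,6-di-O-flanked phenol. Hindered fluoride 5 arylates only the open phenol (rings C, B, A); open fluoride 10 then takes the flanked one (rings E, F). No protecting-group steps.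
4. The second arm is opened by Vilsmeier formylation of ring D in 12 (D2–CHO → D2–OH).
5. No ring is built; the aryl rings are joined in the order D+C → B → E → A → F. Fluorides 5 and 10 come from bromo aldehydes 1 and 6 by Br/Li exchange and NFSI.

Assumption: the target SMILES has no stereocentre or other stereo element, so it is achiral and no stereocontrol is needed; 1, 6 and 11 are taken as catalogue chemicals.

**Route**

Step 1
Reactants: 1 4-bromo-3,5-dimethoxybenzaldehyde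
Product: 2 2-bromo-5-(dimethoxymethyl)-1,3-dimethoxybenzene
Conditions: HC(OMe)3, MeOH, p-TsOH (cat.), reflux
Reagents that add atoms: trimethyl orthoformate COC(OC)OC
Why: Acid-catalysed acetalisation masks the aldehyde against n-BuLi in the next step.

Step 2
Reactants: 2 2-bromo-5-(dimethoxymethyl)-1,3-dimethoxybenzene
Product: 5 4-fluoro-3,5-dimethoxybenzaldehyde, via aryllithium 3 (not isolated), via fluoro acetal 4 (not isolated)
Conditions: n-BuLi, THF, −78 °C; NFSI, −78 °C to rt; then 2 M HCl, rt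
Reagents that add atoms: N-fluorobenzenesulfonimide (NFSI) O=S(=O)(c1ccccc1)N(F)S(=O)(=O)c1ccccc1; water O
Why: Bromine–lithium exchange is regiospecific, the aryllithium is fluorinated by electrophilic N–F transfer, and aqueous acid hydrolyses the acetal.

Step 3
Reactants: 6 4-bromo-2,6-dimethoxybenzaldehyde
Product: 7 5-bromo-2-(dimethoxymethyl)-1,3-dimethoxybenzene
Conditions: HC(OMe)3, MeOH, p-TsOH (cat.), reflux
Reagents that add atoms: trimethyl orthoformate COC(OC)OC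
Why: Acid-catalysed acetalisation of the electron-rich aldehyde, as in step 1.

Step 4
Reactants: 7 5-bromo-2-(dimethoxymethyl)-1,3-dimethoxybenzene
Product: 10 4-fluoro-2,6-dimethoxybenzaldehyde, via aryllithium 8 (not isolated), via fluoro acetal 9 (not isolated)
Conditions: n-BuLi, THF, −78 °C; NFSI, −78 °C to rt; then 2 M HCl, rt
Reagents that add atoms: N-fluorobenzenesulfonimide (NFSI) O=S(=O)(c1ccccc1)N(F)S(=O)(=O)c1ccccc1; water O
Why: Same halogen–lithium exchange, electrophilic fluorination and acetal hydrolysis as step 2, here placing F para to the masked CHO.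

Step 5
Reactants: 11 3,4,5-trimethoxyphenol; 5 4-fluoro-3,5-dimethoxybenzaldehyde
Product: 12 3,5-dimethoxy-4-(3,4,5-trimethoxyphenoxy)benzaldehyde
Conditions: Cs2CO3, DMSO, 120 °C, Ar
Reagents that add atoms: none
Why: SNAr (addition–elimination): the unhindered, electron-rich phenoxide attacks the C–F carbon para to the formyl group, which stabilises the Meisenheimer adduct, and this forms the C4–O–D1 ether.

Step 6
Reactants: 12 3,5-dimethoxy-4-(3,4,5-trimethoxyphenoxy)benzaldehyde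
Product: 14 6-(4-formyl-2,6-dimethoxyphenoxy)-2,3,4-trimethoxybenzaldehyde, via aryl iminium salt 13 (not isolated)
Conditions: POCl3, DMF, 0 to 75 °C; then H2O
Reagents that add atoms: N,N-dimethylformamide CN(C)C=O; water O
Why: Vilsmeier–Haack formylation attacks the only free position type of the electron-rich ring D (C-2 and C-6 are equivalent; ortho to OAr and OMe, para to OMe), while ring C is deactivated by its CHO.

Step 7
Reactants: 14 6-(4-formyl-2,6-dimethoxyphenoxy)-2,3,4-trimethoxybenzaldehyde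
Product: 16 6-(4-hydroxy-2,6-dimethoxyphenoxy)-2,3,4-trimethoxyphenol, via bis-formate 15 (not isolated)
Conditions: mCPBA, CH2Cl2, 0 °C to rt; then MeOH, Et3N (cat.), rt, Ar
Reagents that add atoms: mCPBA OOC(=O)c1cccc(Cl)c1
Why: Double Baeyer–Villiger oxidation: both aryl groups carry ortho/para oxygen donors, so aryl migrates rather than H, and mild methanolysis of the bis-formate gives one open phenol (ring C) and one flanked phenol (ring D).

Step 8
Reactants: 16 6-(4-hydroxy-2,6-dimethoxyphenoxy)-2,3,4-trimethoxyphenol; 5 4-fluoro-3,5-dimethoxybenzaldehyde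
Product: 17 4-[4-(2-hydroxy-3,4,5-trimethoxyphenoxy)-3,5-dimethoxyphenoxy]-3,5-dimethoxybenzaldehyde
Conditions: 5 (1.05 equiv), Cs2CO3 (1.1 equiv), DMSO, 110 °C, Ar
Reagents that add atoms: none
Why: Proposed new method: site-selective SNAr on a bis-phenol, in which about one equivalent of base forms the more acidic, unhindered ring-C phenoxide that attacks the di-ortho-methoxy fluoride 5, whereas the ring-D phenoxide (flanked by OAr and OMe) would have to build a tetra-ortho-oxygenated diaryl ether and stays free; the closest known reaction type is phenoxide SNAr on 4-fluorobenzaldehydes.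

Step 9
Reactants: 17 4-[4-(2-hydroxy-3,4,5-trimethoxyphenoxy)-3,5-dimethoxyphenoxy]-3,5-dimethoxybenzaldehyde; 10 4-fluoro-2,6-dimethoxybenzaldehyde
Product: 18 4-{4-[2-(4-formyl-3,5-dimethoxyphenoxy)-3,4,5-trimethoxyphenoxy]-3,5-dimethoxyphenoxy}-3,5-dimethoxybenzaldehyde
Conditions: 10 (1.3 equiv), K2CO3, DMF, 120 °C, Ar
Reagents that add atoms: none
Why: SNAr: the remaining 2,6-di-O-substituted phenoxide of ring D attacks the sterically open C–F of 10 (para to CHO), which forms the D2–O–E1 ether.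

Step 10
Reactants: 18 4-{4-[2-(4-formyl-3,5-dimethoxyphenoxy)-3,4,5-trimethoxyphenoxy]-3,5-dimethoxyphenoxy}-3,5-dimethoxybenzaldehyde
Product: 20 4-{4-[2-(4-hydroxy-3,5-dimethoxyphenoxy)-3,4,5-trimethoxyphenoxy]-3,5-dimethoxyphenoxy}-3,5-dimethoxyphenol, via bis-formate 19 (not isolated)
Conditions: mCPBA, CH2Cl2, 0 °C to rt; then MeOH, Et3N (cat.), rt, Ar
Reagents that add atoms: mCPBA OOC(=O)c1cccc(Cl)c1
Why: Double Baeyer–Villiger oxidation and formate methanolysis as in step 7, giving the open ring-B phenol and the flanked ring-E phenol.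

Step 11
Reactants: 20 4-{4-[2-(4-hydroxy-3,5-dimethoxyphenoxy)-3,4,5-trimethoxyphenoxy]-3,5-dimethoxyphenoxy}-3,5-dimethoxyphenol; 5 4-fluoro-3,5-dimethoxybenzaldehyde
Product: 21 4-(4-{4-[2-(4-hydroxy-3,5-dimethoxyphenoxy)-3,4,5-trimethoxyphenoxy]-3,5-dimethoxyphenoxy}-3,5-dimethoxyphenoxy)-3,5-dimethoxybenzaldehyde
Conditions: 5 (1.05 equiv), Cs2CO3 (1.1 equiv), DMSO, 110 °C, Ar
Reagents that add atoms: none
Why: Proposed new method: the same sterically and acidity-gated SNAr as step 8, in which the open ring-B phenoxide attacks hindered fluoride 5 while the 2,6-dimethoxy-flanked ring-E phenoxide cannot form a tetra-ortho-oxygenated ether; the closest known reaction type is phenoxide SNAr on 4-fluorobenzaldehydes.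

Step 12
Reactants: 21 4-(4-{4-[2-(4-hydroxy-3,5-dimethoxyphenoxy)-3,4,5-trimethoxyphenoxy]-3,5-dimethoxyphenoxy}-3,5-dimethoxyphenoxy)-3,5-dimethoxybenzaldehyde; 10 4-fluoro-2,6-dimethoxybenzaldehyde
Product: 22 4-[4-(4-{2-[4-(4-formyl-3,5-dimethoxyphenoxy)-3,5-dimethoxyphenoxy]-3,4,5-trimethoxyphenoxy}-3,5-dimethoxyphenoxy)-3,5-dimethoxyphenoxy]-3,5-dimethoxybenzaldehyde
Conditions: 10 (1.3 equiv), K2CO3, DMF, 120 °C, Ar
Reagents that add atoms: none
Why: SNAr of the flanked ring-E phenoxide at the open C–F of 10 forms the last ether (E4–O–F1).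

Step 13
Reactants: 22 4-[4-(4-{2-[4-(4-formyl-3,5-dimethoxyphenoxy)-3,5-dimethoxyphenoxy]-3,4,5-trimethoxyphenoxy}-3,5-dimethoxyphenoxy)-3,5-dimethoxyphenoxy]-3,5-dimethoxybenzaldehyde
Product: 24 4-[4-(4-{2-[4-(4-hydroxy-3,5-dimethoxyphenoxy)-3,5-dimethoxyphenoxy]-3,4,5-trimethoxyphenoxy}-3,5-dimethoxyphenoxy)-3,5-dimethoxyphenoxy]-3,5-dimethoxyphenol, via bis-formate 23 (not isolated)
Conditions: mCPBA, CH2Cl2, 0 °C to rt; then MeOH, Et3N (cat.), rt, Ar
Reagents that add atoms: mCPBA OOC(=O)c1cccc(Cl)c1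
Why: Double Baeyer–Villiger oxidation and formate methanolysis turn the two terminal CHO groups into the A-4 and F-4 hydroxyls of the target.

Step 14
Reactants: 24 4-[4-(4-{2-[4-(4-hydroxy-3,5-dimethoxyphenoxy)-3,5-dimethoxyphenoxy]-3,4,5-trimethoxyphenoxy}-3,5-dimethoxyphenoxy)-3,5-dimethoxyphenoxy]-3,5-dimethoxyphenol
Product: 26 CNP0175585.0 2-[4-(4-{2-[3,5-dihydroxy-4-(3,4,5-trihydroxyphenoxy)phenoxy]-3,4,5-trihydroxyphenoxy}-3,5-dihydroxyphenoxy)-3,5-dihydroxyphenoxy]benzene-1,3,5-triol, via aryl borate 25 (not isolated)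
Conditions: BBr3 (excess), CH2Cl2, −78 °C to rt; then H2O, 0 °C, Ar
Reagents that add atoms: none
Why: Lewis-acid O-demethylation: BBr3 cleaves all thirteen aryl methyl ethers (bromide attacks methyl of the ArO(Me)–BBr3 adduct) while diaryl ethers are inert, and hydrolysis of the aryl borates gives the achiral polyphenol.

**Compound list**
1 | 4-bromo-3,5-dimethoxybenzaldehyde | COc1cc(C=O)cc(OC)c1Br | starting material
2 | 2-bromo-5-(dimethoxymethyl)-1,3-dimethoxybenzene | COc1cc(C(OC)OC)cc(OC)c1Br | intermediate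
3 | [4-(dimethoxymethyl)-2,6-dimethoxyphenyl]lithium | COc1cc(C(OC)OC)cc(OC)c1[Li] | intermediate
4 | 5-(dimethoxymethyl)-2-fluoro-1,3-dimethoxybenzene | COc1cc(C(OC)OC)cc(OC)c1F | intermediate
5 | 4-fluoro-3,5-dimethoxybenzaldehyde | COc1cc(C=O)cc(OC)c1F | intermediate
6 | 4-bromo-2,6-dimethoxybenzaldehyde | COc1cc(Br)cc(OC)c1C=O | starting material
7 | 5-bromo-2-(dimethoxymethyl)-1,3-dimethoxybenzene | COc1cc(Br)cc(OC)c1C(OC)OC | intermediate
8 | [4-(dimethoxymethyl)-3,5-dimethoxyphenyl]lithium | COc1cc([Li])cc(OC)c1C(OC)OC | intermediate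
9 | 2-(dimethoxymethyl)-5-fluoro-1,3-dimethoxybenzene | COc1cc(F)cc(OC)c1C(OC)OC | intermediate
10 | 4-fluoro-2,6-dimethoxybenzaldehyde | COc1cc(F)cc(OC)c1C=O | intermediate
11 | 3,4,5-trimethoxyphenol | COc1cc(O)cc(OC)c1OC | starting material
12 | 3,5-dimethoxy-4-(3,4,5-trimethoxyphenoxy)benzaldehyde | COc1cc(C=O)cc(OC)c1Oc1cc(OC)c(OC)c(OC)c1 | intermediate
13 | N-{[6-(4-formyl-2,6-dimethoxyphenoxy)-2,3,4-trimethoxyphenyl]methylidene}-N-methylmethanaminium dichlorophosphate | COc1cc(C=O)cc(OC)c1Oc1cc(OC)c(OC)c(OC)c1C=[N+](C)C.[O-]P(=O)(Cl)Cl | intermediate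
14 | 6-(4-formyl-2,6-dimethoxyphenoxy)-2,3,4-trimethoxybenzaldehyde | COc1cc(C=O)cc(OC)c1Oc1cc(OC)c(OC)c(OC)c1C=O | intermediate
15 | 4-[2-(formyloxy)-3,4,5-trimethoxyphenoxy]-3,5-dimethoxyphenyl formate | COc1cc(OC=O)cc(OC)c1Oc1cc(OC)c(OC)c(OC)c1OC=O | intermediate
16 | 6-(4-hydroxy-2,6-dimethoxyphenoxy)-2,3,4-trimethoxyphenol | COc1cc(O)cc(OC)c1Oc1cc(OC)c(OC)c(OC)c1O | intermediate
17 | 4-[4-(2-hydroxy-3,4,5-trimethoxyphenoxy)-3,5-dimethoxyphenoxy]-3,5-dimethoxybenzaldehyde | COc1cc(C=O)cc(OC)c1Oc1cc(OC)c(Oc2cc(OC)c(OC)c(OC)c2O)c(OC)c1 | intermediate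
18 | 4-{4-[2-(4-formyl-3,5-dimethoxyphenoxy)-3,4,5-trimethoxyphenoxy]-3,5-dimethoxyphenoxy}-3,5-dimethoxybenzaldehyde | COc1cc(C=O)cc(OC)c1Oc1cc(OC)c(Oc2cc(OC)c(OC)c(OC)c2Oc2cc(OC)c(C=O)c(OC)c2)c(OC)c1 | intermediate
19 | 4-{4-[2-(4-formyloxy-3,5-dimethoxyphenoxy)-3,4,5-trimethoxyphenoxy]-3,5-dimethoxyphenoxy}-3,5-dimethoxyphenyl formate | COc1cc(OC=O)cc(OC)c1Oc1cc(OC)c(Oc2cc(OC)c(OC)c(OC)c2Oc2cc(OC)c(OC=O)c(OC)c2)c(OC)c1 | intermediate
20 | 4-{4-[2-(4-hydroxy-3,5-dimethoxyphenoxy)-3,4,5-trimethoxyphenoxy]-3,5-dimethoxyphenoxy}-3,5-dimethoxyphenol | COc1cc(O)cc(OC)c1Oc1cc(OC)c(Oc2cc(OC)c(OC)c(OC)c2Oc2cc(OC)c(O)c(OC)c2)c(OC)c1 | intermediate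
21 | 4-(4-{4-[2-(4-hydroxy-3,5-dimethoxyphenoxy)-3,4,5-trimethoxyphenoxy]-3,5-dimethoxyphenoxy}-3,5-dimethoxyphenoxy)-3,5-dimethoxybenzaldehyde | COc1cc(C=O)cc(OC)c1Oc1cc(OC)c(Oc2cc(OC)c(Oc3cc(OC)c(OC)c(OC)c3Oc3cc(OC)c(O)c(OC)c3)c(OC)c2)c(OC)c1 | intermediate
22 | 4-[4-(4-{2-[4-(4-formyl-3,5-dimethoxyphenoxy)-3,5-dimethoxyphenoxy]-3,4,5-trimethoxyphenoxy}-3,5-dimethoxyphenoxy)-3,5-dimethoxyphenoxy]-3,5-dimethoxybenzaldehyde | COc1cc(C=O)cc(OC)c1Oc1cc(OC)c(Oc2cc(OC)c(Oc3cc(OC)c(OC)c(OC)c3Oc3cc(OC)c(Oc4cc(OC)c(C=O)c(OC)c4)c(OC)c3)c(OC)c2)c(OC)c1 | intermediate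
23 | 4-[4-(4-{2-[4-(4-formyloxy-3,5-dimethoxyphenoxy)-3,5-dimethoxyphenoxy]-3,4,5-trimethoxyphenoxy}-3,5-dimethoxyphenoxy)-3,5-dimethoxyphenoxy]-3,5-dimethoxyphenyl formate | COc1cc(OC=O)cc(OC)c1Oc1cc(OC)c(Oc2cc(OC)c(Oc3cc(OC)c(OC)c(OC)c3Oc3cc(OC)c(Oc4cc(OC)c(OC=O)c(OC)c4)c(OC)c3)c(OC)c2)c(OC)c1 | intermediate
24 | 4-[4-(4-{2-[4-(4-hydroxy-3,5-dimethoxyphenoxy)-3,5-dimethoxyphenoxy]-3,4,5-trimethoxyphenoxy}-3,5-dimethoxyphenoxy)-3,5-dimethoxyphenoxy]-3,5-dimethoxyphenol (tridecamethyl ether of the target; free OH on rings A and F) | COc1cc(O)cc(OC)c1Oc1cc(OC)c(Oc2cc(OC)c(Oc3cc(OC)c(OC)c(OC)c3Oc3cc(OC)c(Oc4cc(OC)c(O)c(OC)c4)c(OC)c3)c(OC)c2)c(OC)c1 | intermediate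
25 | pentadecakis(dibromoboryl) ether of 26 (every O–H of 26 replaced by O–BBr2) | BrB(Br)Oc1cc(OB(Br)Br)c(Oc2cc(OB(Br)Br)c(Oc3cc(OB(Br)Br)c(Oc4cc(OB(Br)Br)c(OB(Br)Br)c(OB(Br)Br)c4Oc4cc(OB(Br)Br)c(Oc5cc(OB(Br)Br)c(OB(Br)Br)c(OB(Br)Br)c5)c(OB(Br)Br)c4)c(OB(Br)Br)c3)c(OB(Br)Br)c2)c(OB(Br)Br)c1 | intermediate
26 | CNP0175585.0: 2-[4-(4-{2-[3,5-dihydroxy-4-(3,4,5-trihydroxyphenoxy)phenoxy]-3,4,5-trihydroxyphenoxy}-3,5-dihydroxyphenoxy)-3,5-dihydroxyphenoxy]benzene-1,3,5-triol (achiral) | Oc1cc(O)c(Oc2cc(O)c(Oc3cc(O)c(Oc4cc(O)c(O)c(O)c4Oc4cc(O)c(Oc5cc(O)c(O)c(O)c5)c(O)c4)c(O)c3)c(O)c2)c(O)c1 | target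

**Step count and risks**
Total step count: 14.
Longest linear sequence: 12 steps (steps 1, 2, 5–14, from 1 to 26).

Three steps most likely to fail:

- **Step 8** (the same risk recurs in step 11). The gated SNAr may not discriminate cleanly between the open and the flanked phenoxide, or the hindered fluoride may react too slowly. The fallback replaces the steric gate by a halogen placeholder. It sets out from 12: bromination of ring D with NBS (MeCN, 0 °C; ring C is deactivated by CHO) gives the aryl bromide F1. Baeyer–Villiger oxidation (mCPBA, then MeOH/Et3N) passes through the formate F2 to the mono-phenol F3. SNAr of F3 with 5 (Cs2CO3, DMSO) gives the bromo aldehyde F4, with only one phenol present. Miyaura borylation (B2pin2, Pd(OAc)2/SPhos, KOAc, dioxane, 90 °C) gives the pinacol boronate F5. Oxidation of the C–B bond with Me3NO (THF, rt), which spares the aldehyde, comes back to the route at 17.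

- **Step 5.** SNAr at a fluoride flanked by two methoxy groups may be too sluggish. The fallback sets out from 11 and the bromo aldehyde 1 (before its fluorination) and joins them by Pd-catalysed C–O cross-coupling (Pd(OAc)2, t-BuXPhos, K3PO4, toluene, 100 °C). It comes back to the route at 12 and makes no new compound (F0).

- **Step 14.** Thirteen-fold demethylation may be incomplete, and the free polyphenol is air-sensitive and hard to purify. The fallback sets out from 24: demethylate with BBr3 as before but do not isolate the polyphenol. Peracetylate the crude material (Ac2O, pyridine, DMAP) to the pentadecaacetate F6 and purify it on silica, which also removes partly methylated material. Then cleave the acetates by acid transesterification (HCl from AcCl in MeOH, rt, Ar) to come back at 26.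

**Further compounds**
F0 | step 5 | none | none
F1 | step 8 | 4-(2-bromo-3,4,5-trimethoxyphenoxy)-3,5-dimethoxybenzaldehyde | COc1cc(C=O)cc(OC)c1Oc1cc(OC)c(OC)c(OC)c1Br
F2 | step 8 | 4-(2-bromo-3,4,5-trimethoxyphenoxy)-3,5-dimethoxyphenyl formate | COc1cc(OC=O)cc(OC)c1Oc1cc(OC)c(OC)c(OC)c1Br
F3 | step 8 | 4-(2-bromo-3,4,5-trimethoxyphenoxy)-3,5-dimethoxyphenol | COc1cc(O)cc(OC)c1Oc1cc(OC)c(OC)c(OC)c1Br
F4 | step 8 | 4-[4-(2-bromo-3,4,5-trimethoxyphenoxy)-3,5-dimethoxyphenoxy]-3,5-dimethoxybenzaldehyde | COc1cc(C=O)cc(OC)c1Oc1cc(OC)c(Oc2cc(OC)c(OC)c(OC)c2Br)c(OC)c1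
F5 | step 8 | 3,5-dimethoxy-4-{3,5-dimethoxy-4-[3,4,5-trimethoxy-2-(4,4,5,5-tetramethyl-1,3,2-dioxaborolan-2-yl)phenoxy]phenoxy}benzaldehyde | COc1cc(C=O)cc(OC)c1Oc1cc(OC)c(Oc2cc(OC)c(OC)c(OC)c2B3OC(C)(C)C(C)(C)O3)c(OC)c1
F6 | step 14 | pentadecaacetate of 26 (all fifteen OH groups as acetates) | CC(=O)Oc1cc(OC(C)=O)c(Oc2cc(OC(C)=O)c(Oc3cc(OC(C)=O)c(Oc4cc(OC(C)=O)c(OC(C)=O)c(OC(C)=O)c4Oc4cc(OC(C)=O)c(Oc5cc(OC(C)=O)c(OC(C)=O)c(OC(C)=O)c5)c(OC(C)=O)c4)c(OC(C)=O)c3)c(OC(C)=O)c2)c(OC(C)=O)c1
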